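- In a one-step world the free catalyst we weigh in would be the catalyst that turns over, but here impurity first takes free catalyst into spent catalyst, so we reckon with the surviving catalyst W, the charged free catalyst minus the charged impurity: 0.300 mM in cedar and 0.470 mM in ash.

| setting | amber | green | cedar | ash |
|---|---|---|---|---|
| left-handed substrate | 15 mM | 15 mM | 15 mM | 15 mM |
| right-handed substrate | 15 mM | 15 mM | 15 mM | 15 mM |
| reagent | 30 mM | 30 mM | 30.0 mM | 30.0 mM |
| free catalyst | 0.33 mM | 0.46 mM | 0.43 mM | 0.60 mM |
| impurity | 0.13 mM | 0.13 mM | 0.13 mM | 0.13 mM |
| added ligand | 0.25 mM | 0.25 mM | 0.25 mM | 0.25 mM |
| remark | run made earlier | run made earlier |  |  |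
| time |  |  | 5.0 h | 5.0 h |

| run | time / h | right-handed substrate / % | left-handed substrate / % | left-handed product / % |
|---|---|---|---|---|
| amber | 0.667 | 43 | 37 | 10 |
| amber | 1.33 | 42 | 33 | 18 |
| amber | 2.00 | 38 | 28 | 22 |
| amber | 2.50 | 36 | 23 | 25 |
| amber | 3.00 | 32 | 22 | 26 |
| amber | 4.00 | 33 | 17 | 27 |
| green | 0.667 | 42 | 35 | 17 |
| green | 1.33 | 35 | 27 | 26 |
| green | 2.00 | 33 | 19 | 29 |
| green | 2.50 | 30 | 19 | 32 |
| green | 3.00 | 29 | 17 | 34 |
| green | 4.00 | 26 | 13 | 39 |

(each reading ± 1.5 percentage points)

* which one finishes higher in excess of right-handed substrate over left-handed substrate among what is left of the two ("neither" within 2 percentage points) (cedar / ash / neither)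
* excess of right-handed substrate over left-handed substrate among what is left of the two at the end, cedar
* excess of right-handed substrate over left-handed substrate among what is left of the two at the end, ash

- free catalyst is single-handed; left-handed substrate and right-handed substrate are mirror images of each other, charged as a racemate, each of them at the stated concentration
- the numbers in the tables scatter with a standard deviation of 1.5 percentage points
- candidate steps: reagent + free catalyst + left-handed substrate -> free catalyst + left-handed product; free catalyst + added ligand <-> idle complex; reagent -> decomposition product; reagent + free catalyst + right-handed substrate -> free catalyst + right-handed product; free catalyst + impurity -> spent catalyst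
- an excess is the difference of the two amounts in percent of their sum
- an excess is below zero if the other one leads

- Green has 1.65 times the W of amber, and at 0.667 h green's left-handed product over amber's reads 1.70, a ratio carrying the scatter of the readings.
- We therefore use W times time as the clock of these flasks; green's last reading, at 4.00 h, shows a right-handed excess of 33.3%, and on that clock cedar at 5.0 h stands at 1.14 times green's last reading and ash at 1.78 times, so when you come we expect right-handed substrate to lead in both, cedar a little above green's figure and ash well above it.
- Add no added ligand: it turns free catalyst into idle complex, and W stays the same while the free part falls.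
- The forecast gives 38% for cedar and 48% for ash, so ash higher, and says: “Reagent starvation limits ash's lead.”
- The flask gives 39.2% in cedar and 51.3% in ash, so ash finishes higher, as forecast, and the gap comes mainly from the difference in charged free catalyst: ash stands at 51.3% with that difference and at 39.2% without it.

    reagent + free catalyst + left-handed substrate → free catalyst + left-handed product (k = 28.0 M⁻² s⁻¹)
    free catalyst + added ligand ⇌ idle complex, settled at all times (K = 4100 M⁻¹)
    reagent → decomposition product (k = 3.10 × 10⁻⁶ s⁻¹)
    reagent + free catalyst + right-handed substrate → free catalyst + right-handed product (k = 13.0 M⁻² s⁻¹)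
    free catalyst + impurity → spent catalyst (k = 450 M⁻¹ s⁻¹)

- In cedar at 5.00 h, free catalyst at 44.3% and idle complex at 25.5% of the catalyst charged together make up the 69.8% that W gave, beside 30.2% of spent catalyst. The neighbour charged with 1.0 mM of added ligand has the same W, and its free catalyst at 16.7% and idle complex at 53.0% again sum to that share. With less free catalyst than cedar, that neighbour reaches a lower excess than cedar, 20.7% at 5.00 h.

The data stem from a simulated flask for an exercise; scatter was added.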